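**Strategy**

The oxepane (O1, C2–C7) is cut at C5–C6. C5 lies β to C3, so a ketone at C3 makes C4–C5 a homoenolate, and a cyclopropanol at C3 can store it; C6 and its exocyclic C6=C1' alkene are carried as a (Z)-vinyl iodide tethered to O1 through C7. One palladium-catalysed operation opens the cyclopropane, joins C5 to C6 and closes the seven-membered ring with the alkene geometry kept, giving the oxepan-3-one. The precursor is a tertiary ether: quaternary C2, made from (R)-lactic acid and already carrying the complete side chain, bears the cyclopropanol on carbon and the 2-iodobut-2-enyl arm on oxygen.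

Key step: step 14

Remarks on the chemistry:
- Locants: oxepane O1, C2–C7; ethylidene C1', C2'; side chain C1''–C9'' counted from C2.
- (−)-Ipc2BOMe is taken to be the reagent made from (+)-α-pinene.
- In the butynediol-derived arm, iodine must sit on the alkyne carbon next to the future C7 and trans to hydrogen; step 10 places it there by a hydroxyl-directed trans-hydrostannation.

**Route**

Step 1
Reactants: 1 4-methylpent-3-en-1-ol
Product: 2 4-methylpent-3-enal
Conditions: Dess–Martin periodinane, NaHCO3, CH2Cl2, 0 °C; used crude at once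
Reagents that add atoms: none
Why: Dess–Martin oxidation stops at the aldehyde under buffered, non-basic conditions, which should limit migration of the β,γ-alkene into conjugation.

Step 2
Reactants: 2 4-methylpent-3-enal
Product: 3 (3R,4R)-3,7-dimethylocta-1,6-dien-4-ol
Conditions: cis-2-butene, n-BuLi, KOtBu, THF, −78 to −45 °C; (−)-Ipc2BOMe, −78 °C; BF3·OEt2; 2, −78 °C; then NaOH, H2O2
Reagents that add atoms: (Z)-crotyldiisopinocampheylborane (made in the flask from cis-2-butene), C/C=C\CB([C@@H]1C[C@@H]2C[C@H]([C@H]1C)C2(C)C)[C@@H]1C[C@@H]2C[C@H]([C@H]1C)C2(C)C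
Why: Brown crotylboration through a closed chair (Zimmerman–Traxler) transition state, in which the Z geometry of the crotyl group maps onto the syn C3/C4 relationship and the isopinocampheyl groups direct addition to the Si face of the aldehyde, so that 3R and 4R should be set together.

Step 3
Reactants: 3 (3R,4R)-3,7-dimethylocta-1,6-dien-4-ol
Product: 4 1-({[(3R,4R)-3,7-dimethylocta-1,6-dien-4-yl]oxy}methyl)-4-methoxybenzene
Conditions: NaH, PMBCl, TBAI (cat.), DMF, 0 °C to rt
Reagents that add atoms: 4-methoxybenzyl chloride, COc1ccc(CCl)cc1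
Why: Williamson etherification of the sodium alkoxide, which touches neither stereocentre.

Step 4
Reactants: 4 1-({[(3R,4R)-3,7-dimethylocta-1,6-dien-4-yl]oxy}methyl)-4-methoxybenzene
Product: 6 (4R,5R)-5-[(4-methoxybenzyl)oxy]-4,8-dimethylnon-7-en-1-ol, via aldehyde 5 (not isolated)
Conditions: Rh(acac)(CO)2 (1 mol %), Xantphos, CO/H2 (1:1, 10 bar), toluene, 70 °C; then NaBH4, MeOH, 0 °C
Reagents that add atoms: carbon monoxide, [C-]#[O+]
Why: Rhodium-catalysed hydroformylation with a wide-bite-angle diphosphine should place the formyl group on the terminal carbon (the allylic methyl branch disfavours the branched isomer and the trisubstituted alkene is inert), and borohydride reduction of the crude aldehyde gives the primary alcohol.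

Step 5
Reactants: 6 (4R,5R)-5-[(4-methoxybenzyl)oxy]-4,8-dimethylnon-7-en-1-ol
Product: 7 1-({[(5R,6R)-9-iodo-2,6-dimethylnon-2-en-5-yl]oxy}methyl)-4-methoxybenzene
Conditions: I2, PPh3, imidazole, CH2Cl2, 0 °C
Reagents that add atoms: iodine, II
Why: Appel-type iodination (Garegg–Samuelsson conditions) by SN2 displacement of the alkoxyphosphonium ion at the primary carbon.

Step 6
Reactants: 8 (R)-lactic acid; 9 pivalaldehyde
Product: 10 (2R,5R)-2-tert-butyl-5-methyl-1,3-dioxolan-4-one
Conditions: TsOH·H2O (cat.), H2SO4 (cat.), pentane, reflux, Dean–Stark; crystallisation from pentane at low temperature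
Reagents that add atoms: none
Why: Acid-catalysed acetalisation with azeotropic removal of water equilibrates towards the cis-2,5-disubstituted dioxolanone, so the new acetal centre (2R) is set under thermodynamic control by C5 of lactic acid and the minor trans isomer should be removed by crystallisation.

Step 7
Reactants: 10 (2R,5R)-2-tert-butyl-5-methyl-1,3-dioxolan-4-one; 7 1-({[(5R,6R)-9-iodo-2,6-dimethylnon-2-en-5-yl]oxy}methyl)-4-methoxybenzene
Product: 12 (2R,5S)-2-tert-butyl-5-{(4R,5R)-5-[(4-methoxybenzyl)oxy]-4,8-dimethylnon-7-en-1-yl}-5-methyl-1,3-dioxolan-4-one, via lithium enolate 11 (not isolated)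
Conditions: LDA, THF, −78 °C; then 7, DMPU, −78 to −30 °C
Reagents that add atoms: none
Why: Enolate alkylation under self-regeneration of stereocentres (Seebach alkylation), in which deprotonation flattens C5, the tert-butyl group on the acetal carbon shields one face and the iodide enters trans to it, so the side chain takes the place of hydrogen with retention and C5 becomes S.

Step 8
Reactants: 12 (2R,5S)-2-tert-butyl-5-{(4R,5R)-5-[(4-methoxybenzyl)oxy]-4,8-dimethylnon-7-en-1-yl}-5-methyl-1,3-dioxolan-4-one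
Product: 13 methyl (2S,6R,7R)-2-hydroxy-7-[(4-methoxybenzyl)oxy]-2,6,10-trimethylundec-9-enoate
Conditions: NaOMe (cat.), MeOH, 0 °C to rt
Reagents that add atoms: methanol, CO
Why: Methoxide-catalysed transesterification opens the lactone acetal, the hemiacetal alkoxide collapses to pivalaldehyde and the tertiary α-hydroxy methyl ester is left with C2 unchanged.

Step 9
Reactants: 14 but-2-yne-1,4-diol
Product: 15 4-{[tert-butyl(diphenyl)silyl]oxy}but-2-yn-1-ol
Conditions: NaH (1 equiv), THF, 0 °C; TBDPSCl (1 equiv), diol in excess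
Reagents that add atoms: tert-butyl(chloro)diphenylsilane, CC(C)(C)[Si](Cl)(c1ccccc1)c1ccccc1
Why: Monosilylation of the symmetrical diol through its monosodium alkoxide, the excess of diol suppressing the bis-silyl ether.

Step 10
Reactants: 15 4-{[tert-butyl(diphenyl)silyl]oxy}but-2-yn-1-ol
Product: 17 (2Z)-4-{[tert-butyl(diphenyl)silyl]oxy}-2-iodobut-2-en-1-ol, via vinylstannane 16 (not isolated)
Conditions: Bu3SnH, [Cp*RuCl]4 (cat.), CH2Cl2, rt; then I2, 0 °C
Reagents that add atoms: iodine, II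
Why: Hydroxyl-directed ruthenium-catalysed trans-hydrostannation, in which hydrogen bonding of the free OH to the chloride ligand steers tin to the proximal alkyne carbon while H and Sn add trans, followed by iododestannylation with retention, so iodine should end on the carbon next to CH2OH and cis to CH2OSi.

Step 11
Reactants: 17 (2Z)-4-{[tert-butyl(diphenyl)silyl]oxy}-2-iodobut-2-en-1-ol
Product: 18 {[(2Z)-4-bromo-3-iodobut-2-en-1-yl]oxy}(tert-butyl)diphenylsilane
Conditions: CBr4, PPh3, CH2Cl2, 0 °C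
Reagents that add atoms: carbon tetrabromide, BrC(Br)(Br)Br
Why: Appel reaction by SN2 displacement at the primary allylic carbon, which leaves the vinyl iodide and its geometry untouched.

Step 12
Reactants: 13 methyl (2S,6R,7R)-2-hydroxy-7-[(4-methoxybenzyl)oxy]-2,6,10-trimethylundec-9-enoate; 18 {[(2Z)-4-bromo-3-iodobut-2-en-1-yl]oxy}(tert-butyl)diphenylsilane
Product: 19 methyl (2S,6R,7R)-2-{[(2Z)-4-{[tert-butyl(diphenyl)silyl]oxy}-2-iodobut-2-en-1-yl]oxy}-7-[(4-methoxybenzyl)oxy]-2,6,10-trimethylundec-9-enoate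
Conditions: NaH, THF/DMF, 0 °C; 18, TBAI (cat.), 0 °C to rt
Reagents that add atoms: none
Why: Williamson etherification of the tertiary sodium alkoxide with a reactive primary allylic bromide, C2 having no α-hydrogen and therefore no way to epimerise.

Step 13
Reactants: 19 methyl (2S,6R,7R)-2-{[(2Z)-4-{[tert-butyl(diphenyl)silyl]oxy}-2-iodobut-2-en-1-yl]oxy}-7-[(4-methoxybenzyl)oxy]-2,6,10-trimethylundec-9-enoate
Product: 20 1-[(2S,6R,7R)-2-{[(2Z)-4-{[tert-butyl(diphenyl)silyl]oxy}-2-iodobut-2-en-1-yl]oxy}-7-[(4-methoxybenzyl)oxy]-6,10-dimethylundec-9-en-2-yl]cyclopropan-1-ol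
Conditions: EtMgBr (3 equiv, slow addition), Ti(OiPr)4 (0.5 equiv), THF, 0 °C to rt
Reagents that add atoms: ethylmagnesium bromide, CC[Mg]Br
Why: Kulinkovich cyclopropanation, in which the titanacyclopropane formed from EtMgBr and Ti(OiPr)4 adds twice to the ester carbonyl as a 1,2-dicarbanion equivalent with help from the neighbouring ether oxygen, while slow Grignard addition should spare the vinyl iodide and the trisubstituted alkenes do not exchange onto titanium.

Step 14
Reactants: 20 1-[(2S,6R,7R)-2-{[(2Z)-4-{[tert-butyl(diphenyl)silyl]oxy}-2-iodobut-2-en-1-yl]oxy}-7-[(4-methoxybenzyl)oxy]-6,10-dimethylundec-9-en-2-yl]cyclopropan-1-ol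
Product: 23 (2S,6E)-6-(2-{[tert-butyl(diphenyl)silyl]oxy}ethylidene)-2-{(4R,5R)-5-[(4-methoxybenzyl)oxy]-4,8-dimethylnon-7-en-1-yl}-2-methyloxepan-3-one, via alkenylpalladium iodide 21 (not isolated), via palladacycle 22 (not isolated)
Conditions: Pd2(dba)3 (5 mol %), XPhos (12 mol %), Cs2CO3, toluene (0.01 M), 70 °C
Reagents that add atoms: none
Why: Zerovalent palladium bearing XPhos should insert into the C6–I bond of 20 to give 21, carbonate then exchanges iodide for the cyclopropanolate, and strain-driven β-carbon elimination of either C3–CH2 bond (both lead to the same constitution) produces the C5 palladium homoenolate inside palladacycle 22, from which C(sp3)–C(sp2) reductive elimination forms C5–C6. The closest known reaction type is the palladium-catalysed ring-opening cross-coupling of cyclopropanols (ketone homoenolates) with aryl and alkenyl halides, run here in intramolecular form. The oxepane is closed by reductive elimination from the eight-membered palladacycle (Pd, C6, C7, O1, C2, C3, C4, C5), that is by ring contraction at the metal and not by a nucleophilic ring closure. No stereocentre is formed: C2 is quaternary and cannot epimerise next to the new ketone, and the alkene geometry is carried over with retention, iodine cis to C2' in 20 becoming C5 cis to C2' (6E) in 23. The selectivity needed is reductive elimination over β-hydride elimination from C4 (which would give an acyclic vinyl ketone) and over intermolecular coupling; the bulky electron-rich biarylphosphine, the short O1–C7 tether that holds both carbon ligands on one palladium, and high dilution are expected to secure it.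

Step 15
Reactants: 23 (2S,6E)-6-(2-{[tert-butyl(diphenyl)silyl]oxy}ethylidene)-2-{(4R,5R)-5-[(4-methoxybenzyl)oxy]-4,8-dimethylnon-7-en-1-yl}-2-methyloxepan-3-one
Product: 24 (2S,3R,6E)-6-(2-{[tert-butyl(diphenyl)silyl]oxy}ethylidene)-2-{(4R,5R)-5-[(4-methoxybenzyl)oxy]-4,8-dimethylnon-7-en-1-yl}-2-methyloxepan-3-ol
Conditions: (S)-Me-CBS (0.5 equiv), catecholborane, toluene, −78 to −40 °C
Reagents that add atoms: none
Why: Corey–Bakshi–Shibata reduction, in which the ketone binds the oxazaborolidine with the quaternary C2 side as the large group and the C4 methylene as the small one, so the (S)-catalyst should deliver hydride to the face that gives the 3R carbinol (OH cis to the C2 methyl) under catalyst control, while catecholborane at low temperature does not hydroborate the alkenes.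

Step 16
Reactants: 24 (2S,3R,6E)-6-(2-{[tert-butyl(diphenyl)silyl]oxy}ethylidene)-2-{(4R,5R)-5-[(4-methoxybenzyl)oxy]-4,8-dimethylnon-7-en-1-yl}-2-methyloxepan-3-ol
Product: 26 (2S,3R,6E)-6-(2-acetoxyethylidene)-2-{(4R,5R)-5-[(4-methoxybenzyl)oxy]-4,8-dimethylnon-7-en-1-yl}-2-methyloxepan-3-yl acetate, via diol 25 (not isolated)
Conditions: TBAF, THF, 0 °C to rt; then Et3N, DMAP, Ac2O, rt
Reagents that add atoms: acetic anhydride, CC(=O)OC(C)=O
Why: Fluoride cleaves the silyl ether by Si–F bond formation and the resulting diol is acetylated in the same flask by DMAP-catalysed acyl transfer, the PMB ether staying in place.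

Step 17
Reactants: 26 (2S,3R,6E)-6-(2-acetoxyethylidene)-2-{(4R,5R)-5-[(4-methoxybenzyl)oxy]-4,8-dimethylnon-7-en-1-yl}-2-methyloxepan-3-yl acetate
Product: 27 (2S,3R,6E)-6-(2-acetoxyethylidene)-2-[(4R,5R)-5-hydroxy-4,8-dimethylnon-7-en-1-yl]-2-methyloxepan-3-yl acetate
Conditions: DDQ, CH2Cl2/pH 7 buffer, 0 °C
Reagents that add atoms: none
Why: Oxidative PMB cleavage by DDQ (hydride abstraction from the electron-rich benzylic position, then hydrolysis of the oxocarbenium ion) should free the C5'' hydroxyl without touching the acetates or the alkenes.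

**Compound list**

1 | 4-methylpent-3-en-1-ol | CC(C)=CCCO | starting material
2 | 4-methylpent-3-enal | CC(C)=CCC=O | intermediate
3 | (3R,4R)-3,7-dimethylocta-1,6-dien-4-ol | C=C[C@@H](C)[C@H](O)CC=C(C)C | intermediate
4 | 1-({[(3R,4R)-3,7-dimethylocta-1,6-dien-4-yl]oxy}methyl)-4-methoxybenzene | C=C[C@@H](C)[C@H](OCc1ccc(OC)cc1)CC=C(C)C | intermediate
5 | (4R,5R)-5-[(4-methoxybenzyl)oxy]-4,8-dimethylnon-7-enal (not isolated) | O=CCC[C@@H](C)[C@H](OCc1ccc(OC)cc1)CC=C(C)C | intermediate
6 | (4R,5R)-5-[(4-methoxybenzyl)oxy]-4,8-dimethylnon-7-en-1-ol | OCCC[C@@H](C)[C@H](OCc1ccc(OC)cc1)CC=C(C)C | intermediate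
7 | 1-({[(5R,6R)-9-iodo-2,6-dimethylnon-2-en-5-yl]oxy}methyl)-4-methoxybenzene | ICCC[C@@H](C)[C@H](OCc1ccc(OC)cc1)CC=C(C)C | intermediate
8 | (R)-lactic acid | C[C@@H](O)C(=O)O | starting material
9 | pivalaldehyde | CC(C)(C)C=O | starting material
10 | (2R,5R)-2-tert-butyl-5-methyl-1,3-dioxolan-4-one | C[C@H]1O[C@@H](C(C)(C)C)OC1=O | intermediate
11 | lithium (2R)-2-tert-butyl-5-methyl-1,3-dioxol-4-olate (not isolated) | [Li+].CC1=C([O-])O[C@H](C(C)(C)C)O1 | intermediate
12 | (2R,5S)-2-tert-butyl-5-{(4R,5R)-5-[(4-methoxybenzyl)oxy]-4,8-dimethylnon-7-en-1-yl}-5-methyl-1,3-dioxolan-4-one | C[C@@]1(CCC[C@@H](C)[C@H](OCc2ccc(OC)cc2)CC=C(C)C)O[C@@H](C(C)(C)C)OC1=O | intermediate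
13 | methyl (2S,6R,7R)-2-hydroxy-7-[(4-methoxybenzyl)oxy]-2,6,10-trimethylundec-9-enoate | C[C@](O)(CCC[C@@H](C)[C@H](OCc1ccc(OC)cc1)CC=C(C)C)C(=O)OC | intermediate
14 | but-2-yne-1,4-diol | OCC#CCO | starting material
15 | 4-{[tert-butyl(diphenyl)silyl]oxy}but-2-yn-1-ol | OCC#CCO[Si](c1ccccc1)(c1ccccc1)C(C)(C)C | intermediate
16 | (2Z)-4-{[tert-butyl(diphenyl)silyl]oxy}-2-(tributylstannyl)but-2-en-1-ol (not isolated) | OC/C(=C/CO[Si](c1ccccc1)(c1ccccc1)C(C)(C)C)[Sn](CCCC)(CCCC)CCCC | intermediate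
17 | (2Z)-4-{[tert-butyl(diphenyl)silyl]oxy}-2-iodobut-2-en-1-ol | OC/C(I)=C/CO[Si](c1ccccc1)(c1ccccc1)C(C)(C)C | intermediate
18 | {[(2Z)-4-bromo-3-iodobut-2-en-1-yl]oxy}(tert-butyl)diphenylsilane | BrC/C(I)=C/CO[Si](c1ccccc1)(c1ccccc1)C(C)(C)C | intermediate
19 | methyl (2S,6R,7R)-2-{[(2Z)-4-{[tert-butyl(diphenyl)silyl]oxy}-2-iodobut-2-en-1-yl]oxy}-7-[(4-methoxybenzyl)oxy]-2,6,10-trimethylundec-9-enoate | COC(=O)[C@](C)(CCC[C@@H](C)[C@H](OCc1ccc(OC)cc1)CC=C(C)C)OC/C(I)=C/CO[Si](c1ccccc1)(c1ccccc1)C(C)(C)C | intermediate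
20 | 1-[(2S,6R,7R)-2-{[(2Z)-4-{[tert-butyl(diphenyl)silyl]oxy}-2-iodobut-2-en-1-yl]oxy}-7-[(4-methoxybenzyl)oxy]-6,10-dimethylundec-9-en-2-yl]cyclopropan-1-ol | OC1(CC1)[C@](C)(CCC[C@@H](C)[C@H](OCc1ccc(OC)cc1)CC=C(C)C)OC/C(I)=C/CO[Si](c1ccccc1)(c1ccccc1)C(C)(C)C | intermediate
21 | alkenylpalladium iodide from insertion into the C6–I bond of 20, phosphine not drawn (not isolated) | OC1(CC1)[C@](C)(CCC[C@@H](C)[C@H](OCc1ccc(OC)cc1)CC=C(C)C)OC/C([Pd]I)=C/CO[Si](c1ccccc1)(c1ccccc1)C(C)(C)C | intermediate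
22 | eight-membered palladacycle (Pd, C6, C7, O1, C2, C3, C4, C5) with the C3 ketone, phosphine not drawn (not isolated) | CC(C)(C)[Si](c1ccccc1)(c1ccccc1)OC/C=C1\[Pd]CCC(=O)[C@](C)(CCC[C@@H](C)[C@H](OCc2ccc(OC)cc2)CC=C(C)C)OC1 | intermediate
23 | (2S,6E)-6-(2-{[tert-butyl(diphenyl)silyl]oxy}ethylidene)-2-{(4R,5R)-5-[(4-methoxybenzyl)oxy]-4,8-dimethylnon-7-en-1-yl}-2-methyloxepan-3-one | CC(C)(C)[Si](c1ccccc1)(c1ccccc1)OC/C=C1\CCC(=O)[C@](C)(CCC[C@@H](C)[C@H](OCc2ccc(OC)cc2)CC=C(C)C)OC1 | intermediate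
24 | (2S,3R,6E)-6-(2-{[tert-butyl(diphenyl)silyl]oxy}ethylidene)-2-{(4R,5R)-5-[(4-methoxybenzyl)oxy]-4,8-dimethylnon-7-en-1-yl}-2-methyloxepan-3-ol | CC(C)(C)[Si](c1ccccc1)(c1ccccc1)OC/C=C1\CC[C@@H](O)[C@](C)(CCC[C@@H](C)[C@H](OCc2ccc(OC)cc2)CC=C(C)C)OC1 | intermediate
25 | (2S,3R,6E)-6-(2-hydroxyethylidene)-2-{(4R,5R)-5-[(4-methoxybenzyl)oxy]-4,8-dimethylnon-7-en-1-yl}-2-methyloxepan-3-ol (not isolated) | OC/C=C1\CC[C@@H](O)[C@](C)(CCC[C@@H](C)[C@H](OCc2ccc(OC)cc2)CC=C(C)C)OC1 | intermediate
26 | (2S,3R,6E)-6-(2-acetoxyethylidene)-2-{(4R,5R)-5-[(4-methoxybenzyl)oxy]-4,8-dimethylnon-7-en-1-yl}-2-methyloxepan-3-yl acetate | CC(=O)OC/C=C1\CC[C@@H](OC(C)=O)[C@](C)(CCC[C@@H](C)[C@H](OCc2ccc(OC)cc2)CC=C(C)C)OC1 | intermediate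
27 | (2S,3R,6E)-6-(2-acetoxyethylidene)-2-[(4R,5R)-5-hydroxy-4,8-dimethylnon-7-en-1-yl]-2-methyloxepan-3-yl acetate | CC(=O)OC/C=C1\CC[C@@H](OC(C)=O)[C@](C)(CCC[C@@H](C)[C@H](O)CC=C(C)C)OC1 | target

**Step count**

Total: 17 steps. Longest linear sequence: 13 steps (steps 1–5, 7, 8, 12–17).

**Steps most likely to fail**

Step 14 (ring-closing homoenolate coupling). β-Hydride elimination from the C5 alkylpalladium, leading to an acyclic vinyl ketone and loss of iodine, or intermolecular coupling may outrun the ring-closing reductive elimination; the seven-membered intramolecular variant is also less documented than the intermolecular coupling. The fallback forms the same C5–C6 bond by an intramolecular B-alkyl Suzuki–Miyaura coupling, which needs no ketone at C3 during the coupling. It sets out from ester 19. DIBAL-H in CH2Cl2 at −78 °C should give the aldehyde F1, and vinylmagnesium bromide at −78 °C the allylic alcohol F2 as a C3 epimer mixture of no consequence. 9-BBN in excess, the hydroxyl being tolerated, should hydroborate only the terminal vinyl group to the alkylborane F3. Pd(dppf)Cl2, AsPh3 and Cs2CO3 in DMF/THF/water should then couple C5 with the vinyl iodide with retention to the oxepan-3-ol F4. Dess–Martin oxidation brings the route back at oxepanone 23.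

Step 13 (Kulinkovich reaction beside a vinyl iodide). Iodine–magnesium exchange or reduction of the C–I bond by the Grignard reagent or by low-valent titanium may remove iodine or scramble the alkene geometry. The fallback carries tin through the cyclopropanation and introduces iodine afterwards. It sets out from vinylstannane 16, isolated this time, and hydroxy ester 13. CBr4/PPh3 should give the stannyl allylic bromide F5, etherification with the sodium alkoxide of 13 the stannyl ether ester F6, and the Kulinkovich reaction the stannyl cyclopropanol F7. One equivalent of I2 in CH2Cl2 at −78 °C (iododestannylation with retention, much faster than attack on the cyclopropanol) brings the route back at cyclopropanol 20.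

Step 7 (enolate alkylation with an unactivated iodide). The SN2 reaction of the primary iodide may be too slow at the low temperature that the dioxolanone enolate tolerates, so that self-condensation of the enolate wins. The fallback replaces the alkylation by an aldol addition and a deoxygenation. It sets out from enolate 11 and aldehyde 5, isolated after the hydroformylation and before NaBH4. The aldol addition at −78 °C, again trans to the tert-butyl group, should give the β-hydroxy dioxolanone F8, and phenyl chlorothionoformate with pyridine and DMAP the thionocarbonate F9. Bu3SnH/AIBN in toluene at 80 °C (Barton–McCombie deoxygenation) brings the route back at dioxolanone 12.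

**Further compounds**

F1 | step 14 | (2S,6R,7R)-2-{[(2Z)-4-{[tert-butyl(diphenyl)silyl]oxy}-2-iodobut-2-en-1-yl]oxy}-7-[(4-methoxybenzyl)oxy]-2,6,10-trimethylundec-9-enal | O=C[C@](C)(CCC[C@@H](C)[C@H](OCc1ccc(OC)cc1)CC=C(C)C)OC/C(I)=C/CO[Si](c1ccccc1)(c1ccccc1)C(C)(C)C
F2 | step 14 | (4S,8R,9R)-4-{[(2Z)-4-{[tert-butyl(diphenyl)silyl]oxy}-2-iodobut-2-en-1-yl]oxy}-9-[(4-methoxybenzyl)oxy]-4,8,12-trimethyltrideca-1,11-dien-3-ol (C3 epimers) | C=CC(O)[C@](C)(CCC[C@@H](C)[C@H](OCc1ccc(OC)cc1)CC=C(C)C)OC/C(I)=C/CO[Si](c1ccccc1)(c1ccccc1)C(C)(C)C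
F3 | step 14 | (4S,8R,9R)-1-(9-borabicyclo[3.3.1]nonan-9-yl)-4-{[(2Z)-4-{[tert-butyl(diphenyl)silyl]oxy}-2-iodobut-2-en-1-yl]oxy}-9-[(4-methoxybenzyl)oxy]-4,8,12-trimethyltridec-11-en-3-ol (C3 epimers) | OC(CCB1C2CCCC1CCC2)[C@](C)(CCC[C@@H](C)[C@H](OCc1ccc(OC)cc1)CC=C(C)C)OC/C(I)=C/CO[Si](c1ccccc1)(c1ccccc1)C(C)(C)C
F4 | step 14 | (2S,6E)-6-(2-{[tert-butyl(diphenyl)silyl]oxy}ethylidene)-2-{(4R,5R)-5-[(4-methoxybenzyl)oxy]-4,8-dimethylnon-7-en-1-yl}-2-methyloxepan-3-ol (C3 epimers) | CC(C)(C)[Si](c1ccccc1)(c1ccccc1)OC/C=C1\CCC(O)[C@](C)(CCC[C@@H](C)[C@H](OCc2ccc(OC)cc2)CC=C(C)C)OC1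
F5 | step 13 | {[(2Z)-4-bromo-3-(tributylstannyl)but-2-en-1-yl]oxy}(tert-butyl)diphenylsilane | BrC/C(=C/CO[Si](c1ccccc1)(c1ccccc1)C(C)(C)C)[Sn](CCCC)(CCCC)CCCC
F6 | step 13 | methyl (2S,6R,7R)-2-{[(2Z)-4-{[tert-butyl(diphenyl)silyl]oxy}-2-(tributylstannyl)but-2-en-1-yl]oxy}-7-[(4-methoxybenzyl)oxy]-2,6,10-trimethylundec-9-enoate | COC(=O)[C@](C)(CCC[C@@H](C)[C@H](OCc1ccc(OC)cc1)CC=C(C)C)OC/C(=C/CO[Si](c1ccccc1)(c1ccccc1)C(C)(C)C)[Sn](CCCC)(CCCC)CCCC
F7 | step 13 | 1-[(2S,6R,7R)-2-{[(2Z)-4-{[tert-butyl(diphenyl)silyl]oxy}-2-(tributylstannyl)but-2-en-1-yl]oxy}-7-[(4-methoxybenzyl)oxy]-6,10-dimethylundec-9-en-2-yl]cyclopropan-1-ol | OC1(CC1)[C@](C)(CCC[C@@H](C)[C@H](OCc1ccc(OC)cc1)CC=C(C)C)OC/C(=C/CO[Si](c1ccccc1)(c1ccccc1)C(C)(C)C)[Sn](CCCC)(CCCC)CCCC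
F8 | step 7 | (2R,5S)-2-tert-butyl-5-{(4R,5R)-1-hydroxy-5-[(4-methoxybenzyl)oxy]-4,8-dimethylnon-7-en-1-yl}-5-methyl-1,3-dioxolan-4-one (C1'' epimers) | C[C@@]1(C(O)CC[C@@H](C)[C@H](OCc2ccc(OC)cc2)CC=C(C)C)O[C@@H](C(C)(C)C)OC1=O
F9 | step 7 | O-{(4R,5R)-1-[(2R,4S)-2-tert-butyl-4-methyl-5-oxo-1,3-dioxolan-4-yl]-5-[(4-methoxybenzyl)oxy]-4,8-dimethylnon-7-en-1-yl} O-phenyl carbonothioate (C1'' epimers) | C[C@@]1(C(OC(=S)Oc2ccccc2)CC[C@@H](C)[C@H](OCc2ccc(OC)cc2)CC=C(C)C)O[C@@H](C(C)(C)C)OC1=O
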